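The constants are made up; the rest is arithmetic.

The amounts stand nearly level: reagent exceeds substrate by 0.0290 M, so substrate, charged at 0.29 M, is the limiting reagent.

in all of them: time 6.0 min
- red: substrate 0.29 M; reagent 0.319 M (fed, over 4.0 min); temperature 60 °C; all else is in the flask from the start; the feed brings no volume worth counting
- blue: substrate 0.29 M; reagent 0.319 M (fed, over 4.0 min); the addition at 40 °C, then warmed to 60 °C; the feed brings no volume worth counting
- teal: substrate 0.29 M (in portions, 3, over 4.0 min); reagent 0.319 M; temperature 60 °C; first portion at the start, last at 4.0 min
- amber: substrate 0.29 M (fed, over 4.0 min); reagent 0.319 M; temperature 60 °C; all else is in the flask from the start; the feed brings no volume worth counting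

    crystals ⇌ target, rate k1*(cs1 - [target]) while solid is left; crystals form when [target] > cs1 (cs1 = 0.089 M, k1 = 0.0954 s⁻¹)
    substrate + reagent → target, rate k2*[substrate]*[reagent]^1.5 (k2 = 0.0724 M⁻¹·⁵ s⁻¹, Ea2 = 41.0 kJ mol⁻¹)
    (constants at 60 °C)

- what is said of target includes crystals
- crystals is a solid; its amount is given per volume of the solution
- the list of constants is for 60 °C, to be carried to other temperatures by the activation energies

- the best flask by amount of target, in percent of the substrate charged; "all alike" if 1.5 percentage points covers them all (red / blue / teal / amber / all alike)
- amount of target at the end, in percent of the substrate charged, red
- amount of target at the end, in percent of the substrate charged, blue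
- amount of target at the end, in percent of the substrate charged, teal
- amount of target at the end, in percent of the substrate charged, amber

Does step 1 matter to the answer? No, because target is counted together with crystals, so what is asked is what step 2 has made.

How can step 2 be reckoned by hand? Treat the excess as a small correction. Once both are fully in, reagent stands above substrate by the excess, so I call the level amount u, substrate plus 0.600 of the excess. While the excess is small beside u, the rate is close to k2 times u to the power 2.50. The amount u starts from 0.307 M. On that law, u to the power −1.50 climbs steadily and reaches 2 times its starting value after 0.900 min, and this time is the level clock.

What does the clock give with everything charged at once at 60 °C? After 6.0 min, target stands at 78.7 %.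

But no flask here is charged at once, so what does dosing cost? Material fed steadily arrives on average after 2.00 min, which is half of the dosing time, and the portions in teal average the same. Taking that off the running time gives 71.7 % for red, teal and amber.

And blue? Its rate constant during the addition is 0.389 of the hot one. Taking the warming as instant, it runs for 2.78 min of hot time, which gives 64.5 %. That lies 7.2 percentage points below the others, outside the margin of 1.5 points.

The clock cannot separate the hot flasks, so which of them leads? At half of its charge, fed reagent gives 0.354 of the full rate, while fed substrate gives 0.500. I therefore commit to amber.

The forecast also named amber, with 67.2 %, 61.7 %, 67.6 % and 69 % for red, blue, teal and amber, saying that “reagent stays high throughout”.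

The simulation gives amber as best, with red 68.1 %, blue 62.7 %, teal 68.0 % and amber 69.6 %.

Blue has not come to rest at 6.00 min, for it still holds 37.3 % of its substrate. Started from that reading, the level clock of 0.900 min gives 93.6 % target at 25 min, and blue stands at 92.8 % then. At 60.0 min blue reads 97.9 %. Started from its own end reading, the clock gives amber 99.4 % at 60.0 min, where amber reads 98.0 %. Amber then still holds 2.02 % of its substrate, and its reagent, at 10.9 % of its charge, stands above the 9.09 % that the excess leaves.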